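**Strategy**

The ten-membered carbocycle (C1–C10) is disconnected at the C1–C10 bond. The C1–C10 oxirane with C15H2OAc on C1 is treated as a masked allylic alcohol, a C10 carbinol flanked by a C1=C15 exocyclic methylene, and this array is what addition of a C1 alkenylchromium to a C10 aldehyde produces. One operation therefore forms C1–C10, closes the ring and sets C10, the stereocentre from which both oxirane carbons are later derived by tartrate-controlled epoxidation and epoxide transposition. The cyclisation substrate is an acyclic 2-iodo-1-alkene aldehyde carrying the Z-enone (C4=C5–C6=O) and the E-tetrasubstituted C8=C11 alkene, with C12 as a silyl ether.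

Key step: step 14

Remark on numbering: ring carbons are C1–C10 (C1 = oxirane carbon bearing C15H2OAc, C4=C5 with C14H3 on C5, C6 = ketone, C8 = spiro carbon, C10 = oxirane CH); C11 on C8 carries C13H3 and C12H2OAc; the target is (1R,4Z,8S,10R,11S).
Remark on consistency: syn epoxidation of the E-configured C8=C11 alkene (C7 cis to C13) can give only (8S,11S) or (8R,11R), and C10 must be S in 32 because it is inverted in step 17.
Assumption: 16 is bought (it is also one C-silylation step from 4-pentyn-1-ol).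
Assumption: the ligand enantiomer that gives (S)-32 in step 14 is fixed in a pilot run by MTPA ester analysis, and the antipode is used if the sense is reversed.

Step 1
Reactants: 1 ethyl 2-methyl-3-oxobutanoate (ethyl 2-methylacetoacetate); 2 formaldehyde (as paraformaldehyde)
Product: 5 4-hydroxy-3-methyl-5,6-dihydro-2H-pyran-2-one, via dianion 3 (not isolated), via hydroxy keto ester 4 (not isolated)
Conditions: NaH, THF, 0 °C; n-BuLi, 0 °C; (CH2O)n, 0 °C to rt; then 1 M NaOH, rt; HCl to pH 1
Reagents that add atoms: none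
Why: The dianion of the β-keto ester reacts with formaldehyde only at its terminal, more reactive carbanion (γ-selective aldol addition), and saponification followed by acidification closes the six-membered lactone (lactonisation), isolated as its stable enol, with no stereocentre formed.

Step 2
Reactants: 5 4-hydroxy-3-methyl-5,6-dihydro-2H-pyran-2-one
Product: 6 3-methyl-2-oxo-5,6-dihydro-2H-pyran-4-yl trifluoromethanesulfonate
Conditions: Tf2O, i-Pr2NEt, CH2Cl2, −78 °C
Reagents that add atoms: trifluoromethanesulfonic anhydride, O=S(=O)(OS(=O)(=O)C(F)(F)F)C(F)(F)F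
Why: Enol triflate formation by O-sulfonylation of the cyclic vinylogous acid is regiochemically unambiguous, and the ring locks the lactone carbonyl (future C12) cis to the ring methylene (future C9) across the future C8=C11 bond.

Step 3
Reactants: 6 3-methyl-2-oxo-5,6-dihydro-2H-pyran-4-yl trifluoromethanesulfonate; 7 allyltributylstannane
Product: 8 3-methyl-4-(prop-2-en-1-yl)-5,6-dihydro-2H-pyran-2-one
Conditions: Pd2(dba)3 (2.5 mol %), AsPh3 (20 mol %), LiCl, NMP, rt
Reagents that add atoms: none
Why: Stille cross-coupling of the electron-poor alkenyl triflate with the allylstannane replaces the triflate at C8 with retention, LiCl assisting transmetalation, so the tetrasubstituted alkene geometry is inherited from the ring.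

Step 4
Reactants: 8 3-methyl-4-(prop-2-en-1-yl)-5,6-dihydro-2H-pyran-2-one
Product: 10 (Z)-N-methoxy-N,2-dimethyl-3-[2-(triethylsilyloxy)ethyl]hexa-2,5-dienamide, via chloromagnesium alkoxide 9 (not isolated)
Conditions: MeNH(OMe)·HCl, i-PrMgCl, THF, −20 to 0 °C; then TESCl, DMAP (cat.), 0 °C to rt
Reagents that add atoms: N,O-dimethylhydroxylamine hydrochloride, CNOC.Cl; chlorotriethylsilane, CC[Si](Cl)(CC)CC
Why: Weinreb aminolysis of the lactone by the chloromagnesium amide and silylation of the released magnesium alkoxide in the same flask separate the two oxygen termini (C10 as TES ether, C12 as amide) before the Z-configured hydroxy amide can relactonise.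

Step 5
Reactants: 10 (Z)-N-methoxy-N,2-dimethyl-3-[2-(triethylsilyloxy)ethyl]hexa-2,5-dienamide
Product: 12 (Z)-2-methyl-3-[2-(triethylsilyloxy)ethyl]hexa-2,5-dien-1-ol, via enal 11 (not isolated)
Conditions: i-Bu2AlH, THF, −78 °C; then MeOH, NaBH4, −78 to 0 °C; Rochelle salt work-up
Reagents that add atoms: none
Why: Reduction of the Weinreb amide stops at the chelated hemiaminal, and the hindered enal released on methanol quench is reduced 1,2 by NaBH4 in the same flask, which gives the C12 allylic alcohol without handling the isomerisable Z-enal.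

Step 6
Reactants: 12 (Z)-2-methyl-3-[2-(triethylsilyloxy)ethyl]hexa-2,5-dien-1-ol
Product: 13 (Z)-1-(tert-butyldimethylsilyloxy)-2-methyl-3-[2-(triethylsilyloxy)ethyl]hexa-2,5-diene
Conditions: TBSCl, imidazole, CH2Cl2, 0 °C to rt
Reagents that add atoms: tert-butyldimethylsilyl chloride, CC(C)(C)[Si](C)(C)Cl
Why: Silylation of the primary allylic alcohol (TBSCl, imidazole) gives an ether that outlasts the later acid removal of the TES groups.

Step 7
Reactants: 13 (Z)-1-(tert-butyldimethylsilyloxy)-2-methyl-3-[2-(triethylsilyloxy)ethyl]hexa-2,5-diene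
Product: 15 (E)-5-(tert-butyldimethylsilyloxy)-4-methyl-3-[2-(triethylsilyloxy)ethyl]pent-3-enal, via diol 14 (not isolated)
Conditions: OsO4 (2 mol %), NMO, acetone/H2O, 0 °C; then NaIO4, NaHCO3, 0 °C to rt
Reagents that add atoms: N-methylmorpholine N-oxide, C[N+]1([O-])CCOCC1 (oxygen relayed through OsO4)
Why: Upjohn dihydroxylation takes place only at the unhindered monosubstituted alkene, osmylation and osmate hydrolysis at the crowded, allylically oxygenated tetrasubstituted C8=C11 alkene being far slower, and buffered periodate glycol cleavage then gives the C6 aldehyde.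

Step 8
Reactants: 16 5-(trimethylsilyl)pent-4-yn-1-ol
Product: 17 5-(trimethylsilyl)pent-4-ynal
Conditions: TEMPO (10 mol %), PhI(OAc)2, CH2Cl2, rt
Reagents that add atoms: none
Why: TEMPO-catalysed oxidation with PhI(OAc)2 stops at the aldehyde and leaves the silylalkyne untouched.

Step 9
Reactants: 18 ethyltriphenylphosphonium bromide; 17 5-(trimethylsilyl)pent-4-ynal
Product: 22 (Z)-(6-iodohept-5-en-1-yn-1-yl)trimethylsilane, via ethylidene ylide 19 (not isolated), via iodoethylphosphonium iodide 20 (not isolated), via iodo ylide 21 (not isolated)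
Conditions: n-BuLi, THF, 0 °C to rt; I2, −78 °C; NaN(SiMe3)2, −78 to −20 °C; then 17, −78 °C to rt
Reagents that add atoms: iodine, [I][I]
Why: Stork–Zhao olefination with the α-iodo ylide gives the (Z)-2-iodo-2-alkene through the kinetically preferred cis-oxaphosphetane, placing iodine cis to the C3 chain as the Z-enone requires.

Step 10
Reactants: 22 (Z)-(6-iodohept-5-en-1-yn-1-yl)trimethylsilane; 15 (E)-5-(tert-butyldimethylsilyloxy)-4-methyl-3-[2-(triethylsilyloxy)ethyl]pent-3-enal
Product: 26 (5Z,9E)-11-(tert-butyldimethylsilyloxy)-6,10-dimethyl-7-(triethylsilyloxy)-9-[2-(triethylsilyloxy)ethyl]undeca-5,9-dien-1-yne (racemic at C6), via alkenyllithium 23 (not isolated), via lithium alkoxide 24 (not isolated), via silylalkyne 25 (not isolated)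
Conditions: t-BuLi (2 equiv per 22), Et2O, −78 °C; 15 in THF, −78 °C; TESCl, −78 to 0 °C; then MeOH, K2CO3, rt
Reagents that add atoms: chlorotriethylsilane, CC[Si](Cl)(CC)CC
Why: Lithium–iodine exchange occurs with retention of alkene geometry, the configurationally stable alkenyllithium adds 1,2 to the aldehyde to form C5–C6 (C6 is formed racemic and is later oxidised), the alkoxide is capped as its TES ether, and methoxide-catalysed protodesilylation then frees the terminal alkyne in the same flask.

Step 11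
Reactants: 26 (5Z,9E)-11-(tert-butyldimethylsilyloxy)-6,10-dimethyl-7-(triethylsilyloxy)-9-[2-(triethylsilyloxy)ethyl]undeca-5,9-dien-1-yne
Product: 28 (5Z,9E)-11-(tert-butyldimethylsilyloxy)-2-iodo-6,10-dimethyl-7-(triethylsilyloxy)-9-[2-(triethylsilyloxy)ethyl]undeca-1,5,9-triene, via iodoalkenylborane 27 (not isolated)
Conditions: B-iodo-9-BBN, pentane, −20 °C; AcOH, 0 °C; aq. NaHCO3
Reagents that add atoms: B-iodo-9-borabicyclo[3.3.1]nonane, IB1C2CCCC1CCC2
Why: Syn iodoboration of the terminal alkyne by B-iodo-9-BBN puts iodine on the internal carbon C1 and protodeboronation by AcOH leaves the 2-iodo-1-alkene (haloboration–protonolysis), conditions under which silyl ethers and the tri- and tetrasubstituted alkenes are inert.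

Step 12
Reactants: 28 (5Z,9E)-11-(tert-butyldimethylsilyloxy)-2-iodo-6,10-dimethyl-7-(triethylsilyloxy)-9-[2-(triethylsilyloxy)ethyl]undeca-1,5,9-triene
Product: 29 (5Z,9E)-11-(tert-butyldimethylsilyloxy)-9-(2-hydroxyethyl)-2-iodo-6,10-dimethylundeca-1,5,9-trien-7-ol
Conditions: PPTS (0.2 equiv), MeOH/CH2Cl2 1:1, 0 °C to rt
Reagents that add atoms: none
Why: Acid-catalysed methanolysis removes the primary and the secondary TES ether while the less labile TBS ether at C12 survives (selective desilylation).

Step 13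
Reactants: 29 (5Z,9E)-11-(tert-butyldimethylsilyloxy)-9-(2-hydroxyethyl)-2-iodo-6,10-dimethylundeca-1,5,9-trien-7-ol
Product: 30 (3E,6Z)-3-[1-(tert-butyldimethylsilyloxy)propan-2-ylidene]-10-iodo-6-methyl-5-oxoundeca-6,10-dienal
Conditions: (COCl)2, DMSO, CH2Cl2, −78 °C; i-Pr2NEt, −78 to −40 °C; pH 7 buffer
Reagents that add atoms: none
Why: In the Swern oxidation both hydroxyls are converted into alkoxysulfonium salts before base is added, so no hydroxy aldehyde can close to a lactol and over-oxidise, and the cold amine-induced elimination gives the skipped keto aldehyde without migration of C8=C11 into conjugation.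

Step 14
Reactants: 30 (3E,6Z)-3-[1-(tert-butyldimethylsilyloxy)propan-2-ylidene]-10-iodo-6-methyl-5-oxoundeca-6,10-dienal
Product: 32 (2Z,7S,9E)-9-[1-(tert-butyldimethylsilyloxy)propan-2-ylidene]-7-hydroxy-2-methyl-6-methylidenecyclodec-2-en-1-one, via alkenylchromium 31 (not isolated)
Conditions: CrCl2 (6 equiv), chiral 2-(4-isopropyl-4,5-dihydrooxazol-2-yl)anilide methanesulfonamide ligand, Et3N, NiCl2(2,9-dimethyl-1,10-phenanthroline) (0.2 equiv), LiCl, MeCN/THF, rt; 30 added by syringe pump to about 2 mM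
Reagents that add atoms: none
Why: Zerovalent nickel, formed from NiCl2 by CrCl2, inserts into the C1–I bond and passes the alkenyl group to trivalent chromium, and the sulfonamide-ligated alkenylchromium adds to the C10 aldehyde (Nozaki–Hiyama–Kishi reaction in its ligand-controlled, ring-closing form, the closest known type being chromium-mediated medium-ring and macrocyclic closures of iodoalkene aldehydes). The ten-membered carbocycle closes in a 10-exo-trig mode, C1 attacking the formyl carbon whose oxygen stays outside the ring. C10 is the only new stereocentre and, since 30 has none, its configuration rests on the chiral ligand bound to chromium (reagent control); any (R)-carbinol is removed in step 15, where only the (S)-enantiomer is epoxidised quickly. The step needs the aldehyde to win over the C6 ketone, which could otherwise close a six-membered ring from C1; alkenylchromium reagents add to aldehydes far faster than to ketones, and this ketone is a conjugated, α-branched enone. It also needs cyclisation to beat dimerisation, which slow addition at high dilution and the two rigid turn elements (Z C4=C5 and the C8=C11 alkylidene) favour, and the non-basic medium leaves the acidic C7 and C9 methylenes untouched.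

Step 15
Reactants: 32 (2Z,7S,9E)-9-[1-(tert-butyldimethylsilyloxy)propan-2-ylidene]-7-hydroxy-2-methyl-6-methylidenecyclodec-2-en-1-one
Product: 33 (3R,6Z,10E,12S)-10-[1-(tert-butyldimethylsilyloxy)propan-2-ylidene]-12-hydroxy-7-methyl-1-oxaspiro[2.9]dodec-6-en-8-one (target numbering 1R,10S)
Conditions: Ti(OiPr)4 (0.2 equiv), L-(+)-diisopropyl tartrate (0.3 equiv), t-BuOOH (1.2 equiv), 4 Å MS, CH2Cl2, −20 °C
Reagents that add atoms: tert-butyl hydroperoxide, CC(C)(C)OO
Why: Sharpless asymmetric epoxidation in its kinetic-resolution mode epoxidises the (S)-carbinol, the fast-reacting enantiomer with L-(+)-tartrate, on the C1=C15 face syn to the titanium-bound C10 oxygen to give the erythro (1R,10S) epoxy alcohol, leaves any (R)-carbinol behind, and does not touch the merely homoallylic C8=C11 alkene or the enone.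

Step 16
Reactants: 33 (3R,6Z,10E,12S)-10-[1-(tert-butyldimethylsilyloxy)propan-2-ylidene]-12-hydroxy-7-methyl-1-oxaspiro[2.9]dodec-6-en-8-one
Product: 34 (3R,6Z,10E,12S)-10-[1-(tert-butyldimethylsilyloxy)propan-2-ylidene]-7-methyl-8-oxo-1-oxaspiro[2.9]dodec-6-en-12-yl methanesulfonate
Conditions: MsCl, Et3N, CH2Cl2, −20 °C
Reagents that add atoms: methanesulfonyl chloride, CS(=O)(=O)Cl
Why: Mesylation through the sulfene activates the hindered secondary C10 hydroxyl with retention of configuration.

Step 17
Reactants: 34 (3R,6Z,10E,12S)-10-[1-(tert-butyldimethylsilyloxy)propan-2-ylidene]-7-methyl-8-oxo-1-oxaspiro[2.9]dodec-6-en-12-yl methanesulfonate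
Product: 36 [(1R,4Z,8E,10R)-8-[1-(tert-butyldimethylsilyloxy)propan-2-ylidene]-5-methyl-6-oxo-11-oxabicyclo[8.1.0]undec-4-en-1-yl]methyl acetate, via caesium alkoxide 35 (not isolated)
Conditions: CsOAc, 18-crown-6, toluene, 60 °C
Reagents that add atoms: caesium acetate, CC(=O)[O-].[Cs+]
Why: Acetate opens the terminal oxirane at the primary carbon C15 by SN2 attack, and the tertiary C1 alkoxide thus released displaces the C10 mesylate with inversion (3-exo-tet ring closure, a Payne-type epoxide transposition), which gives the ring-cis (1R,10R) oxirane and the C15 acetate in one operation, direct SN2 attack of acetate at the neopentyl-like C10 being much slower.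

Step 18
Reactants: 36 [(1R,4Z,8E,10R)-8-[1-(tert-butyldimethylsilyloxy)propan-2-ylidene]-5-methyl-6-oxo-11-oxabicyclo[8.1.0]undec-4-en-1-yl]methyl acetate
Product: 37 [(1R,4Z,8E,10R)-8-(1-hydroxypropan-2-ylidene)-5-methyl-6-oxo-11-oxabicyclo[8.1.0]undec-4-en-1-yl]methyl acetate
Conditions: HF·pyridine, pyridine, THF, 0 °C
Reagents that add atoms: none
Why: Pyridine-buffered HF·pyridine cleaves the primary TBS ether (fluoride-mediated desilylation) without opening the trisubstituted oxirane or removing the acetate.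

Step 19
Reactants: 37 [(1R,4Z,8E,10R)-8-(1-hydroxypropan-2-ylidene)-5-methyl-6-oxo-11-oxabicyclo[8.1.0]undec-4-en-1-yl]methyl acetate
Product: 38 [(1R,4Z,8S,10R,3'S)-3'-(hydroxymethyl)-3',5-dimethyl-6-oxospiro[11-oxabicyclo[8.1.0]undec-4-ene-8,2'-oxirane]-1-yl]methyl acetate
Conditions: Ti(OiPr)4 (0.5 equiv), L-(+)-diethyl tartrate (0.6 equiv), t-BuOOH, 4 Å MS, CH2Cl2, −25 °C
Reagents that add atoms: tert-butyl hydroperoxide, CC(C)(C)OO
Why: Sharpless asymmetric epoxidation of the primary tetrasubstituted allylic alcohol with L-(+)-tartrate, the enantiomer that converts geraniol into its (2S,3S)-epoxide, delivers oxygen to the face of C8=C11 that gives (8S,11S), reagent control overriding the remote ring stereocentres, while the enone and the existing oxirane are not substrates.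

Step 20
Reactants: 38 [(1R,4Z,8S,10R,3'S)-3'-(hydroxymethyl)-3',5-dimethyl-6-oxospiro[11-oxabicyclo[8.1.0]undec-4-ene-8,2'-oxirane]-1-yl]methyl acetate
Product: 39 [(1R,4Z,8S,10R,3'S)-3'-(acetoxymethyl)-3',5-dimethyl-6-oxospiro[11-oxabicyclo[8.1.0]undec-4-ene-8,2'-oxirane]-1-yl]methyl acetate (CNP0185847.4)
Conditions: Ac2O, pyridine, DMAP (cat.), CH2Cl2, 0 °C
Reagents that add atoms: acetic anhydride, CC(=O)OC(C)=O
Why: Acetylation of the primary C12 hydroxyl under pyridine/DMAP nucleophilic catalysis completes the diacetate under conditions too mild to trigger β-elimination of the C8 oxirane next to the C6 ketone.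

**Compound list**

1 | ethyl 2-methyl-3-oxobutanoate (ethyl 2-methylacetoacetate) | CCOC(=O)C(C)C(C)=O | starting material
2 | formaldehyde (used as paraformaldehyde) | C=O | starting material
3 | sodium lithium dianion of 1 (not isolated) | CCOC(=O)[C-](C)C(=O)[CH2-].[Na+].[Li+] | intermediate
4 | ethyl 5-hydroxy-2-methyl-3-oxopentanoate (formed as its metal salt, not isolated) | CCOC(=O)C(C)C(=O)CCO | intermediate
5 | 4-hydroxy-3-methyl-5,6-dihydro-2H-pyran-2-one | CC1=C(O)CCOC1=O | intermediate
6 | 3-methyl-2-oxo-5,6-dihydro-2H-pyran-4-yl trifluoromethanesulfonate | CC1=C(OS(=O)(=O)C(F)(F)F)CCOC1=O | intermediate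
7 | allyltributylstannane | C=CC[Sn](CCCC)(CCCC)CCCC | starting material
8 | 3-methyl-4-(prop-2-en-1-yl)-5,6-dihydro-2H-pyran-2-one | C=CCC1=C(C)C(=O)OCC1 | intermediate
9 | chloromagnesium alkoxide of (Z)-3-(2-hydroxyethyl)-N-methoxy-N,2-dimethylhexa-2,5-dienamide (not isolated) | C=CC/C(CC[O-])=C(\C)C(=O)N(C)OC.[Mg+2].[Cl-] | intermediate
10 | (Z)-N-methoxy-N,2-dimethyl-3-[2-(triethylsilyloxy)ethyl]hexa-2,5-dienamide | C=CC/C(CCO[Si](CC)(CC)CC)=C(\C)C(=O)N(C)OC | intermediate
11 | (Z)-2-methyl-3-[2-(triethylsilyloxy)ethyl]hexa-2,5-dienal (not isolated) | C=CC/C(CCO[Si](CC)(CC)CC)=C(\C)C=O | intermediate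
12 | (Z)-2-methyl-3-[2-(triethylsilyloxy)ethyl]hexa-2,5-dien-1-ol | C=CC/C(CCO[Si](CC)(CC)CC)=C(\C)CO | intermediate
13 | (Z)-1-(tert-butyldimethylsilyloxy)-2-methyl-3-[2-(triethylsilyloxy)ethyl]hexa-2,5-diene | C=CC/C(CCO[Si](CC)(CC)CC)=C(\C)CO[Si](C)(C)C(C)(C)C | intermediate
14 | (E)-6-(tert-butyldimethylsilyloxy)-5-methyl-4-[2-(triethylsilyloxy)ethyl]hex-4-ene-1,2-diol (racemic, not isolated) | OCC(O)C/C(CCO[Si](CC)(CC)CC)=C(\C)CO[Si](C)(C)C(C)(C)C | intermediate
15 | (E)-5-(tert-butyldimethylsilyloxy)-4-methyl-3-[2-(triethylsilyloxy)ethyl]pent-3-enal | O=CC/C(CCO[Si](CC)(CC)CC)=C(\C)CO[Si](C)(C)C(C)(C)C | intermediate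
16 | 5-(trimethylsilyl)pent-4-yn-1-ol | OCCCC#C[Si](C)(C)C | starting material
17 | 5-(trimethylsilyl)pent-4-ynal | O=CCCC#C[Si](C)(C)C | intermediate
18 | ethyltriphenylphosphonium bromide | CC[P+](c1ccccc1)(c1ccccc1)c1ccccc1.[Br-] | starting material
19 | ethylidenetriphenylphosphorane (not isolated) | CC=P(c1ccccc1)(c1ccccc1)c1ccccc1 | intermediate
20 | (1-iodoethyl)triphenylphosphonium iodide (not isolated) | CC(I)[P+](c1ccccc1)(c1ccccc1)c1ccccc1.[I-] | intermediate
21 | (1-iodoethylidene)triphenylphosphorane (not isolated) | CC(I)=P(c1ccccc1)(c1ccccc1)c1ccccc1 | intermediate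
22 | (Z)-(6-iodohept-5-en-1-yn-1-yl)trimethylsilane | C/C(I)=C/CCC#C[Si](C)(C)C | intermediate
23 | [7-(trimethylsilyl)hept-2-en-6-yn-2-yl]lithium, lithium cis to the C3 chain (not isolated) | C/C([Li])=C/CCC#C[Si](C)(C)C | intermediate
24 | lithium alkoxide of the C6 carbinol from 23 and 15 (racemic, not isolated) | C[Si](C)(C)C#CCC/C=C(/C)C([O-])C/C(CCO[Si](CC)(CC)CC)=C(\C)CO[Si](C)(C)C(C)(C)C.[Li+] | intermediate
25 | (5Z,9E)-11-(tert-butyldimethylsilyloxy)-6,10-dimethyl-7-(triethylsilyloxy)-9-[2-(triethylsilyloxy)ethyl]-1-(trimethylsilyl)undeca-5,9-dien-1-yne (racemic, not isolated) | C[Si](C)(C)C#CCC/C=C(/C)C(O[Si](CC)(CC)CC)C/C(CCO[Si](CC)(CC)CC)=C(\C)CO[Si](C)(C)C(C)(C)C | intermediate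
26 | (5Z,9E)-11-(tert-butyldimethylsilyloxy)-6,10-dimethyl-7-(triethylsilyloxy)-9-[2-(triethylsilyloxy)ethyl]undeca-5,9-dien-1-yne (racemic) | C#CCC/C=C(/C)C(O[Si](CC)(CC)CC)C/C(CCO[Si](CC)(CC)CC)=C(\C)CO[Si](C)(C)C(C)(C)C | intermediate
27 | (Z)-2-iodo-1-alkenyl-9-BBN adduct of 26, boron cis to iodine (not isolated) | I/C(CC/C=C(/C)C(O[Si](CC)(CC)CC)C/C(CCO[Si](CC)(CC)CC)=C(\C)CO[Si](C)(C)C(C)(C)C)=C\B1C2CCCC1CCC2 | intermediate
28 | (5Z,9E)-11-(tert-butyldimethylsilyloxy)-2-iodo-6,10-dimethyl-7-(triethylsilyloxy)-9-[2-(triethylsilyloxy)ethyl]undeca-1,5,9-triene (racemic) | C=C(I)CC/C=C(/C)C(O[Si](CC)(CC)CC)C/C(CCO[Si](CC)(CC)CC)=C(\C)CO[Si](C)(C)C(C)(C)C | intermediate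
29 | (5Z,9E)-11-(tert-butyldimethylsilyloxy)-9-(2-hydroxyethyl)-2-iodo-6,10-dimethylundeca-1,5,9-trien-7-ol (racemic) | C=C(I)CC/C=C(/C)C(O)C/C(CCO)=C(\C)CO[Si](C)(C)C(C)(C)C | intermediate
30 | (3E,6Z)-3-[1-(tert-butyldimethylsilyloxy)propan-2-ylidene]-10-iodo-6-methyl-5-oxoundeca-6,10-dienal | C=C(I)CC/C=C(/C)C(=O)C/C(=C(\C)CO[Si](C)(C)C(C)(C)C)CC=O | intermediate
31 | C1 alkenylchromium dichloride derived from 30 (trivalent chromium, sulfonamide ligand omitted, not isolated) | C=C([Cr](Cl)Cl)CC/C=C(/C)C(=O)C/C(=C(\C)CO[Si](C)(C)C(C)(C)C)CC=O | intermediate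
32 | (2Z,7S,9E)-9-[1-(tert-butyldimethylsilyloxy)propan-2-ylidene]-7-hydroxy-2-methyl-6-methylidenecyclodec-2-en-1-one | C=C1CC/C=C(/C)C(=O)C/C(=C(\C)CO[Si](C)(C)C(C)(C)C)C[C@@H]1O | intermediate
33 | (3R,6Z,10E,12S)-10-[1-(tert-butyldimethylsilyloxy)propan-2-ylidene]-12-hydroxy-7-methyl-1-oxaspiro[2.9]dodec-6-en-8-one | C1O[C@]12CC/C=C(/C)C(=O)C/C(=C(\C)CO[Si](C)(C)C(C)(C)C)C[C@@H]2O | intermediate
34 | (3R,6Z,10E,12S)-10-[1-(tert-butyldimethylsilyloxy)propan-2-ylidene]-7-methyl-8-oxo-1-oxaspiro[2.9]dodec-6-en-12-yl methanesulfonate | C1O[C@]12CC/C=C(/C)C(=O)C/C(=C(\C)CO[Si](C)(C)C(C)(C)C)C[C@@H]2OS(C)(=O)=O | intermediate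
35 | caesium C1 alkoxide formed by acetate opening of 34 at C15 (1R,10S; not isolated) | CC(=O)OC[C@]1([O-])CC/C=C(/C)C(=O)C/C(=C(\C)CO[Si](C)(C)C(C)(C)C)C[C@@H]1OS(C)(=O)=O.[Cs+] | intermediate
36 | [(1R,4Z,8E,10R)-8-[1-(tert-butyldimethylsilyloxy)propan-2-ylidene]-5-methyl-6-oxo-11-oxabicyclo[8.1.0]undec-4-en-1-yl]methyl acetate | CC(=O)OC[C@]12CC/C=C(/C)C(=O)C/C(=C(\C)CO[Si](C)(C)C(C)(C)C)C[C@H]1O2 | intermediate
37 | [(1R,4Z,8E,10R)-8-(1-hydroxypropan-2-ylidene)-5-methyl-6-oxo-11-oxabicyclo[8.1.0]undec-4-en-1-yl]methyl acetate | CC(=O)OC[C@]12CC/C=C(/C)C(=O)C/C(=C(\C)CO)C[C@H]1O2 | intermediate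
38 | [(1R,4Z,8S,10R,3'S)-3'-(hydroxymethyl)-3',5-dimethyl-6-oxospiro[11-oxabicyclo[8.1.0]undec-4-ene-8,2'-oxirane]-1-yl]methyl acetate | CC(=O)OC[C@]12CC/C=C(/C)C(=O)C[C@]3(C[C@H]1O2)O[C@@]3(C)CO | intermediate
39 | [(1R,4Z,8S,10R,3'S)-3'-(acetoxymethyl)-3',5-dimethyl-6-oxospiro[11-oxabicyclo[8.1.0]undec-4-ene-8,2'-oxirane]-1-yl]methyl acetate (CNP0185847.4) | CC(=O)OC[C@]12CC/C=C(/C)C(=O)C[C@]3(C[C@H]1O2)O[C@@]3(C)COC(C)=O | target

**Step count**

Total step count: 20. Longest linear sequence: 18 steps (steps 1–7 and 10–20, from 1); iodide 22 comes from a two-step branch (steps 8–9).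

**Steps most likely to fail**

Step 14. The ligand-bound alkenylchromium may discriminate poorly between the two faces of the aldehyde in the strained ten-membered transition state, so that the ring closes with little or no enantiocontrol. The fallback sets out from 30 and moves the origin of absolute configuration from the carbon–carbon bond formation to a kinetic resolution. The ring is closed with CrCl2 and catalytic NiCl2 in DMSO/THF at high dilution without chiral ligand, which should give the racemic C10 carbinol F1. F1 is then submitted to the titanium/L-(+)-tartrate epoxidation of step 15 with about 0.6 equivalent of t-BuOOH. Only the (S)-enantiomer is epoxidised at a useful rate, so the route is rejoined at 33, and the unreacted (R)-carbinol F2 is separated.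

Step 17. Acetate may act as a base instead of a nucleophile: it could eliminate the C10 mesylate towards C9, or enolise C7 so that C8=C11 moves into conjugation, before the slow opening of the oxirane at C15 occurs. The fallback sets out from 33 and separates opening and ring closure. Ti(OiPr)4 and AcOH in CH2Cl2 should deliver acetate to the terminal carbon C15 of the 2,3-epoxy alcohol unit under titanium chelation, giving the C1,C10-diol C15-acetate F3. Mesylation then takes place only at the secondary C10 hydroxyl, the tertiary C1 hydroxyl being inert, to give hydroxy mesylate F4. Cs2CO3 in MeCN at room temperature closes the C1–C10 oxirane with inversion at C10, and the route is rejoined at 36.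

Step 19. Oxygen transfer to the crowded tetrasubstituted alkene of the rigid epoxy macrocycle may be slow. Titanium alkoxide could then open the acetoxymethyl oxirane or transesterify the C15 acetate, and facial control could erode. The fallback sets out from 32 and carries out both epoxidations before either sensitive group exists. HF·pyridine removes the TBS group to give diol F5. A single titanium/L-(+)-tartrate epoxidation with excess t-BuOOH should then oxidise both allylic alcohols, each in its matched sense, to bis-epoxy diol F6. The primary C12 hydroxyl is acetylated selectively (Ac2O, 2,4,6-collidine, −20 °C) to give monoacetate F7, and the C10 hydroxyl is mesylated to give mesylate F8. The CsOAc transposition of step 17, run at the lowest temperature that gives conversion, then leads directly to 39.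

**Further compounds**

F1 | step 14 | racemic (2Z,9E)-9-[1-(tert-butyldimethylsilyloxy)propan-2-ylidene]-7-hydroxy-2-methyl-6-methylidenecyclodec-2-en-1-one | C=C1CC/C=C(/C)C(=O)C/C(=C(\C)CO[Si](C)(C)C(C)(C)C)CC1O
F2 | step 14 | (2Z,7R,9E)-9-[1-(tert-butyldimethylsilyloxy)propan-2-ylidene]-7-hydroxy-2-methyl-6-methylidenecyclodec-2-en-1-one | C=C1CC/C=C(/C)C(=O)C/C(=C(\C)CO[Si](C)(C)C(C)(C)C)C[C@H]1O
F3 | step 17 | [(1R,2S,4E,7Z)-4-[1-(tert-butyldimethylsilyloxy)propan-2-ylidene]-1,2-dihydroxy-7-methyl-6-oxocyclodec-7-en-1-yl]methyl acetate | CC(=O)OC[C@]1(O)CC/C=C(/C)C(=O)C/C(=C(\C)CO[Si](C)(C)C(C)(C)C)C[C@@H]1O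
F4 | step 17 | [(1R,2S,4E,7Z)-4-[1-(tert-butyldimethylsilyloxy)propan-2-ylidene]-1-hydroxy-2-(methanesulfonyloxy)-7-methyl-6-oxocyclodec-7-en-1-yl]methyl acetate | CC(=O)OC[C@]1(O)CC/C=C(/C)C(=O)C/C(=C(\C)CO[Si](C)(C)C(C)(C)C)C[C@@H]1OS(C)(=O)=O
F5 | step 19 | (2Z,7S,9E)-7-hydroxy-9-(1-hydroxypropan-2-ylidene)-2-methyl-6-methylidenecyclodec-2-en-1-one | C=C1CC/C=C(/C)C(=O)C/C(=C(\C)CO)C[C@@H]1O
F6 | step 19 | bis-epoxy diol, C1–C15 and C8–C11 oxiranes with free C10 and C12 hydroxyls (target numbering 1R,8S,10S,11S) | C1O[C@]12CC/C=C(/C)C(=O)C[C@]3(C[C@@H]2O)O[C@@]3(C)CO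
F7 | step 19 | C12 acetate of F6 with free C10 hydroxyl (1R,8S,10S,11S) | C1O[C@]12CC/C=C(/C)C(=O)C[C@]3(C[C@@H]2O)O[C@@]3(C)COC(C)=O
F8 | step 19 | C10 methanesulfonate of F7 (1R,8S,10S,11S) | C1O[C@]12CC/C=C(/C)C(=O)C[C@]3(C[C@@H]2OS(C)(=O)=O)O[C@@]3(C)COC(C)=O
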